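**Retrosynthetic overview**
Lignan numbering: ring A is the 3,4-dimethoxyphenyl group on C7, ring B the catechol on C7', and ring C the lactone C8–C9(=O)–O–C9'–C8'.
Feature: C8 carries the acceptor carbonyl C9 and C7' carries the electron-rich ring B, so the target is read as a push–pull cyclopropane (C8, C8', C7') fused to ring C whose C8–C7' bond has been cut reductively.
Disconnections, backwards: the catechol O–benzyl bonds; epimerisation at C8; the C8–C7' bond (reductive opening); then C8–C8' and C8–C7' together, by intramolecular carbene addition to the (E)-cinnamyl alkene of an allylic α-diazoester.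
The diazoester is assembled from caffeic acid (ring B arm), acetylketene from the dioxinone (C8 and C9) and veratryl alcohol (ring A arm) by acetoacetate C-alkylation and deacetylative diazo transfer.
Ring order: rings A and B are bought; ring C and the cyclopropane form together in step 7; the cyclopropane is opened again in step 8.

Key step: step 7

Remark on the chemistry: Rh2(4R-MPPIM)4 is the dirhodium tetrakis-amidate of methyl (4R)-2-oxo-1-(3-phenylpropanoyl)imidazolidine-4-carboxylate (both rhodium atoms divalent); its sense of induction is assumed to be the one known for allylic diazoacetates, where S-configured ligands lead to the (1R,5S) lactone sense, so the R-ligand is taken for the (1S,5R) sense needed here, and the S-catalyst would be used instead if the α-benzyl group reversed the preference.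

Step 1
Reactants: 1 caffeic acid
Product: 2 benzyl (E)-3-[3,4-bis(benzyloxy)phenyl]prop-2-enoate
Conditions: BnBr (3.5 equiv), K2CO3 (4 equiv), DMF, 60 °C
Reagents that add atoms: benzyl bromide, BrCc1ccccc1
Why: Williamson etherification of both phenols and SN2 esterification of the carboxylate by benzyl bromide run together under carbonate base, and the (E)-alkene is not touched.

Step 2
Reactants: 2 benzyl (E)-3-[3,4-bis(benzyloxy)phenyl]prop-2-enoate
Product: 3 (E)-3-[3,4-bis(benzyloxy)phenyl]prop-2-en-1-ol
Conditions: i-Bu2AlH (2.5 equiv), CH2Cl2, −78 °C → 0 °C; aq. potassium sodium tartrate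
Reagents that add atoms: none
Why: Aluminium hydride reduction of the cinnamate ester gives the allylic alcohol because i-Bu2AlH at low temperature adds 1,2 to the ester and neither reduces the alkene nor cleaves benzyl ethers.

Step 3
Reactants: 3 (E)-3-[3,4-bis(benzyloxy)phenyl]prop-2-en-1-ol; 4 2,2,6-trimethyl-4H-1,3-dioxin-4-one
Product: 6 (E)-3-[3,4-bis(benzyloxy)phenyl]prop-2-en-1-yl 3-oxobutanoate, via acetylketene 5 (not isolated)
Conditions: toluene, 110 °C, acetone distilled off
Reagents that add atoms: none
Why: Thermal retro-[4+2] fragmentation of the dioxinone releases acetylketene, which acylates the primary allylic alcohol (acetoacetylation) under neutral conditions well below the temperature of a Carroll rearrangement.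

Step 4
Reactants: 7 veratryl alcohol (3,4-dimethoxybenzyl alcohol)
Product: 8 3,4-dimethoxybenzyl bromide
Conditions: PBr3 (0.4 equiv), Et2O, 0 °C; used at once
Reagents that add atoms: phosphorus tribromide, BrP(Br)Br
Why: Substitution of a primary benzylic alcohol by bromide through its phosphite ester is fast at 0 °C, and the labile bromide is carried on without storage.

Step 5
Reactants: 6 (E)-3-[3,4-bis(benzyloxy)phenyl]prop-2-en-1-yl 3-oxobutanoate; 8 3,4-dimethoxybenzyl bromide
Product: 10 (E)-3-[3,4-bis(benzyloxy)phenyl]prop-2-en-1-yl 2-(3,4-dimethoxybenzyl)-3-oxobutanoate (racemic), via sodium enolate 9 (not isolated)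
Conditions: NaH (1.0 equiv), THF, 0 °C; then 8 (0.95 equiv), 0 °C → rt
Reagents that add atoms: none
Why: Acetoacetic ester alkylation, in which the stabilised sodium enolate is C-alkylated in an SN2 reaction by the reactive benzylic bromide, a slight deficit of bromide limits double alkylation, and the new centre is racemic and is erased in step 6.

Step 6
Reactants: 10 (E)-3-[3,4-bis(benzyloxy)phenyl]prop-2-en-1-yl 2-(3,4-dimethoxybenzyl)-3-oxobutanoate
Product: 11 (E)-3-[3,4-bis(benzyloxy)phenyl]prop-2-en-1-yl 2-diazo-3-(3,4-dimethoxyphenyl)propanoate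
Conditions: p-ABSA (1.5 equiv), DBU (2 equiv), MeCN, 0 °C → rt
Reagents that add atoms: 4-acetamidobenzenesulfonyl azide (p-ABSA), CC(=O)Nc1ccc(cc1)S(=O)(=O)N=[N+]=[N-]
Why: Deacylative Regitz diazo transfer, in which the DBU enolate attacks the sulfonyl azide and the adduct, having no α-hydrogen left, fragments by transfer of the acetyl group to the sulfonamide nitrogen, leaving the α-diazoester with the (E)-alkene and all ethers intact.

Step 7
Reactants: 11 (E)-3-[3,4-bis(benzyloxy)phenyl]prop-2-en-1-yl 2-diazo-3-(3,4-dimethoxyphenyl)propanoate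
Product: 12 (1S,5R,6S)-6-[3,4-bis(benzyloxy)phenyl]-1-(3,4-dimethoxybenzyl)-3-oxabicyclo[3.1.0]hexan-2-one (cis-fused, aryl exo)
Conditions: Rh2(4R-MPPIM)4 (2 mol%), CH2Cl2, 40 °C, slow addition of 11 over about 10 h
Reagents that add atoms: none
Why: The dirhodium amidate expels N2 from 11 to give an electrophilic rhodium carbene at C8, which adds to the C8'=C7' styrenyl alkene in a concerted, asynchronous [2+1] event in which C8–C8' leads and C8–C7' follows, the developing positive charge at benzylic C7' being stabilised by ring B. The closest known reaction type is the enantioselective intramolecular cyclopropanation of allylic diazoacetates and α-diazopropionates with chiral dirhodium carboxamidates. Ring C closes in a 5-exo mode through the C9–O–C9' tether by the C8–C8' bond, and the three-membered ring closes by the C8–C7' bond in the same event, so the ring fusion can only be cis. C8' is set by the alkene face that the chiral amidate ligands leave open to the carbene, C8 follows from C8' through the enforced cis fusion, and C7' follows from retention of the (E)-alkene geometry, which places ring B exo. The step needs chemoselectivity for alkene addition over 1,2-hydride shift from C7 and it needs enantiofacial control; the first is served by the less electrophilic amidate-ligated carbene, by the electron-rich alkene held five atoms away and by slow addition, the second by an imidazolidinone ligand suited to (E)-disubstituted allylic esters.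

Step 8
Reactants: 12 (1S,5R,6S)-6-[3,4-bis(benzyloxy)phenyl]-1-(3,4-dimethoxybenzyl)-3-oxabicyclo[3.1.0]hexan-2-one
Product: 14 (3RS,4R)-4-[3,4-bis(benzyloxy)benzyl]-3-(3,4-dimethoxybenzyl)dihydrofuran-2(3H)-one (C8 epimers), via samarium enolate 13 (not isolated)
Conditions: SmI2 (2.5 equiv), HMPA (10 equiv), t-BuOH (2 equiv), THF, −78 °C → 0 °C; aq. NH4Cl
Reagents that add atoms: none
Why: Reductive ring opening of an acceptor cyclopropane by single-electron transfer, in which SmI2–HMPA reduces the lactone carbonyl to a ketyl-type radical anion, the exocyclic C8–C7' bond (best aligned with the carbonyl π system and leaving a benzylic radical stabilised by ring B) fragments, a second electron and t-BuOH turn C7' into CH2, and protonation of the trivalent samarium enolate gives the lactone as C8 epimers while C8' and the benzyl ethers are untouched.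

Step 9
Reactants: 14 (3RS,4R)-4-[3,4-bis(benzyloxy)benzyl]-3-(3,4-dimethoxybenzyl)dihydrofuran-2(3H)-one
Product: 15 (3R,4R)-4-[3,4-bis(benzyloxy)benzyl]-3-(3,4-dimethoxybenzyl)dihydrofuran-2(3H)-one
Conditions: DBU (0.5 equiv), toluene, 80 °C
Reagents that add atoms: none
Why: Base-mediated epimerisation through the lactone enolate under thermodynamic control should converge on the more stable 3,4-trans arrangement of the two benzyl arms, so C8 becomes R relative to the fixed, non-enolisable C8'.

Step 10
Reactants: 15 (3R,4R)-4-[3,4-bis(benzyloxy)benzyl]-3-(3,4-dimethoxybenzyl)dihydrofuran-2(3H)-one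
Product: 16 (3R,4R)-4-(3,4-dihydroxybenzyl)-3-(3,4-dimethoxybenzyl)dihydrofuran-2(3H)-one (target)
Conditions: H2 (1 atm), 10% Pd/C, EtOAc–EtOH, rt
Reagents that add atoms: none
Why: Catalytic hydrogenolysis of the two benzyl aryl ethers over Pd/C is neutral, so the methyl ethers, the lactone and both stereocentres should be retained.

**Compound list**
1 | caffeic acid | O=C(O)/C=C/c1ccc(O)c(O)c1 | starting material
2 | benzyl (E)-3-[3,4-bis(benzyloxy)phenyl]prop-2-enoate | O=C(OCc1ccccc1)/C=C/c1ccc(OCc2ccccc2)c(OCc2ccccc2)c1 | intermediate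
3 | (E)-3-[3,4-bis(benzyloxy)phenyl]prop-2-en-1-ol | OC/C=C/c1ccc(OCc2ccccc2)c(OCc2ccccc2)c1 | intermediate
4 | 2,2,6-trimethyl-4H-1,3-dioxin-4-one | CC1=CC(=O)OC(C)(C)O1 | starting material
5 | acetylketene (not isolated) | CC(=O)C=C=O | intermediate
6 | (E)-3-[3,4-bis(benzyloxy)phenyl]prop-2-en-1-yl 3-oxobutanoate | CC(=O)CC(=O)OC/C=C/c1ccc(OCc2ccccc2)c(OCc2ccccc2)c1 | intermediate
7 | veratryl alcohol (3,4-dimethoxybenzyl alcohol) | COc1ccc(CO)cc1OC | starting material
8 | 3,4-dimethoxybenzyl bromide | COc1ccc(CBr)cc1OC | intermediate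
9 | sodium enolate of 6 (not isolated) | [Na+].CC([O-])=CC(=O)OC/C=C/c1ccc(OCc2ccccc2)c(OCc2ccccc2)c1 | intermediate
10 | (E)-3-[3,4-bis(benzyloxy)phenyl]prop-2-en-1-yl 2-(3,4-dimethoxybenzyl)-3-oxobutanoate (racemic) | COc1ccc(CC(C(C)=O)C(=O)OC/C=C/c2ccc(OCc3ccccc3)c(OCc3ccccc3)c2)cc1OC | intermediate
11 | (E)-3-[3,4-bis(benzyloxy)phenyl]prop-2-en-1-yl 2-diazo-3-(3,4-dimethoxyphenyl)propanoate | COc1ccc(CC(=[N+]=[N-])C(=O)OC/C=C/c2ccc(OCc3ccccc3)c(OCc3ccccc3)c2)cc1OC | intermediate
12 | (1S,5R,6S)-6-[3,4-bis(benzyloxy)phenyl]-1-(3,4-dimethoxybenzyl)-3-oxabicyclo[3.1.0]hexan-2-one | O=C1OC[C@@H]2[C@@H](c3ccc(OCc4ccccc4)c(OCc4ccccc4)c3)[C@]12Cc1ccc(OC)c(OC)c1 | intermediate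
13 | diiodosamarium (trivalent samarium) enolate of the ring-opened lactone (not isolated) | COc1ccc(CC2=C(O[Sm](I)I)OC[C@@H]2Cc2ccc(OCc3ccccc3)c(OCc3ccccc3)c2)cc1OC | intermediate
14 | (3RS,4R)-4-[3,4-bis(benzyloxy)benzyl]-3-(3,4-dimethoxybenzyl)dihydrofuran-2(3H)-one | COc1ccc(CC2C(=O)OC[C@@H]2Cc2ccc(OCc3ccccc3)c(OCc3ccccc3)c2)cc1OC | intermediate
15 | (3R,4R)-4-[3,4-bis(benzyloxy)benzyl]-3-(3,4-dimethoxybenzyl)dihydrofuran-2(3H)-one | COc1ccc(C[C@H]2C(=O)OC[C@@H]2Cc2ccc(OCc3ccccc3)c(OCc3ccccc3)c2)cc1OC | intermediate
16 | (3R,4R)-4-(3,4-dihydroxybenzyl)-3-(3,4-dimethoxybenzyl)dihydrofuran-2(3H)-one | COc1ccc(C[C@H]2C(=O)OC[C@@H]2Cc2ccc(O)c(O)c2)cc1OC | target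

**Step count and risks**
Total step count: 10. Longest linear sequence: 9 steps (steps 1, 2, 3, 5, 6, 7, 8, 9 and 10 from caffeic acid); step 4 is a one-step branch.

Steps most likely to fail:

1. Step 7. Migration of a hydride from C7 to the carbene carbon may outrun addition to the alkene, and facial discrimination may be weak with the α-branched carbene. The fallback sets out from 6 and comes back at 15. Diazo transfer to 6 (p-ABSA, Et3N, MeCN) should give (E)-3-[3,4-bis(benzyloxy)phenyl]prop-2-en-1-yl 2-diazo-3-oxobutanoate F1. Deacetylation with aqueous LiOH in MeCN should give (E)-3-[3,4-bis(benzyloxy)phenyl]prop-2-en-1-yl diazoacetate F2, whose carbene has no neighbouring hydrogen. Cyclopropanation with Rh2(4R-MPPIM)4 in CH2Cl2 at 40 °C, the precedented diazoacetate case, should give (1S,5R,6R)-6-[3,4-bis(benzyloxy)phenyl]-3-oxabicyclo[3.1.0]hexan-2-one F3. Opening with SmI2–HMPA–t-BuOH as in step 8 passes through the trivalent samarium enolate F4 and should give (R)-4-[3,4-bis(benzyloxy)benzyl]dihydrofuran-2(3H)-one F5. Deprotonation with LiN(SiMe3)2 in THF at −78 °C gives the lithium enolate F6, which bromide 8 should alkylate anti to the C8' substituent, giving the trans lactone 15 directly. The ring A arm is then attached by enolate alkylation, and steps 8 and 9 are not needed.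

2. Step 8. Electron transfer to the lactone carbonyl may be sluggish, or the carbonyl group may be reduced further once the ring has opened. The fallback sets out from 12 and comes back at 16. Hydrogenation over Pd/C (H2, 3 atm, EtOAc–AcOH) should cleave the donor–acceptor C8–C7' bond and both benzyl ethers in one operation, giving (3RS,4R)-4-(3,4-dihydroxybenzyl)-3-(3,4-dimethoxybenzyl)dihydrofuran-2(3H)-one F7. Equilibration of F7 with DBU in degassed THF under argon, followed by mild acidic work-up, should then give 16.

3. Step 5. A second alkylation of the product enolate and decomposition of the labile benzylic bromide may erode the mono-alkylation. The fallback sets out from 6 and comes back at 10. Condensation of 6 with commercial 3,4-dimethoxybenzaldehyde under L-proline catalysis (CH2Cl2, rt) gives the benzylidene acetoacetate (E)-3-[3,4-bis(benzyloxy)phenyl]prop-2-en-1-yl 2-(3,4-dimethoxybenzylidene)-3-oxobutanoate F8. F8 is reduced in the same flask by diethyl 2,6-dimethyl-1,4-dihydropyridine-3,5-dicarboxylate to 10 (Knoevenagel condensation followed by conjugate transfer hydrogenation). This sequence can only mono-alkylate and needs no bromide.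

**Further compounds**
F1 | step 7 | (E)-3-[3,4-bis(benzyloxy)phenyl]prop-2-en-1-yl 2-diazo-3-oxobutanoate | CC(=O)C(=[N+]=[N-])C(=O)OC/C=C/c1ccc(OCc2ccccc2)c(OCc2ccccc2)c1
F2 | step 7 | (E)-3-[3,4-bis(benzyloxy)phenyl]prop-2-en-1-yl diazoacetate | [N-]=[N+]=CC(=O)OC/C=C/c1ccc(OCc2ccccc2)c(OCc2ccccc2)c1
F3 | step 7 | (1S,5R,6R)-6-[3,4-bis(benzyloxy)phenyl]-3-oxabicyclo[3.1.0]hexan-2-one | O=C1OC[C@@H]2[C@@H](c3ccc(OCc4ccccc4)c(OCc4ccccc4)c3)[C@H]12
F4 | step 7 | diiodosamarium (trivalent samarium) enolate of (R)-4-[3,4-bis(benzyloxy)benzyl]dihydrofuran-2(3H)-one | I[Sm](I)OC1=C[C@@H](Cc2ccc(OCc3ccccc3)c(OCc3ccccc3)c2)CO1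
F5 | step 7 | (R)-4-[3,4-bis(benzyloxy)benzyl]dihydrofuran-2(3H)-one | O=C1C[C@@H](Cc2ccc(OCc3ccccc3)c(OCc3ccccc3)c2)CO1
F6 | step 7 | lithium enolate of (R)-4-[3,4-bis(benzyloxy)benzyl]dihydrofuran-2(3H)-one | [Li+].[O-]C1=C[C@@H](Cc2ccc(OCc3ccccc3)c(OCc3ccccc3)c2)CO1
F7 | step 8 | (3RS,4R)-4-(3,4-dihydroxybenzyl)-3-(3,4-dimethoxybenzyl)dihydrofuran-2(3H)-one | COc1ccc(CC2C(=O)OC[C@@H]2Cc2ccc(O)c(O)c2)cc1OC
F8 | step 5 | (E)-3-[3,4-bis(benzyloxy)phenyl]prop-2-en-1-yl 2-(3,4-dimethoxybenzylidene)-3-oxobutanoate | COc1ccc(C=C(C(C)=O)C(=O)OC/C=C/c2ccc(OCc3ccccc3)c(OCc3ccccc3)c2)cc1OC
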